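## Structural features

- The target is a 2,3-dihydro-1-benzofuran: a benzo ring (C3a to C7a) fused to a dihydrofuran ring (O1, C2, C3). C2 carries a 3,4-dihydroxyphenyl group, C3 a 3,5-dihydroxyphenyl group, and C5 (para to O1) an (E)-3,5-dihydroxystyryl arm.
- C2 and C3 are adjacent stereocentres, both S, with the two aryl groups trans. Trans is also the more stable arrangement on the five-membered ring.
- Fragile elements are the six free phenols (the catechol is air-sensitive), the E-stilbene (light, acid), and the doubly benzylic C3–H. The C2–O1 bond is a para-oxygenated benzyl aryl ether and ionises easily under acid.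
- The benzo ring has one carbon substituent and no oxygen other than O1, so it offers no directing group for placing the C5 carbon para to O1.
- The real difficulty is the absolute configuration of two contiguous benzylic centres in a molecule with no other handle, combined with a final unmasking of six phenols that must not open the dihydrofuran.
- The key step exploits that O1, C2, C3, C3a and C7a have the connectivity and oxidation level of a trans-4,5-diaryl γ-butyrolactone (C7a the carbonyl carbon, C3a the α-carbon). The missing C4 to C7, with the substituent on C5, map onto C6, C5, C4 and C3 of a 5-carboxy-2-pyrone.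
- Both stereocentres therefore sit on a small lactone, where they can be set by asymmetric ketone reduction and corrected by equilibration before the aromatic ring exists.

## Logic of the disconnections

**18 to 17.** The six phenolic O–H bonds are taken back to O–CH3. Free phenols would not survive the enolate, hydride and phosphonate-anion steps, and methyl is the one ether that survives every step and lets all aryl building blocks be bought. The gain is that the polyphenol appears only at the end. The demand is a cold Lewis-acid demethylation that leaves C2–O1 and the stilbene intact.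

**17 to 15 + 16.** The stilbene C=C is cut. A benzylic phosphonate and a non-enolisable aryl aldehyde give the E-alkene reliably, and one of the three aryl units is removed. The forward step must be E-selective and its base must not remove the C3 hydrogen.

**15 to 14 to 13.** No skeletal bond is cut. The C5 carbon is taken back through the alcohol to the ester, because an ester is what the pyrone delivers. The demand is two functional-group steps that leave the cyclic benzylic ether alone.

**13 to 9 + 10 (key).** C3a–C4 and C7–C7a are cut, and the CO2 bridge and the silanol are restored. This removes the whole benzo ring and leaves a five-membered ring that already carries both stereocentres. The gain is that the arene is made with its substitution pattern rather than functionalised afterwards. The demands are: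
- C3 of 9 must bond to C6 of 10 and the acetal carbon to C3 of 10.
- Aromatisation must eject the silanolate and not O1.
- The two stereocentres must remain spectators. They are (4R,5S) in 9 and (2S,3S) in 13; the change of letter at the 3,5-dimethoxyphenyl-bearing carbon is a change of CIP rank only, because C3a outranks that aryl group once it is aromatic.

**9 to 8.** The O–Si bond is cut. Enolisation can occur only at C3 of 8. The forward step must silylate on oxygen and the product must be isolated dry.

**8 to 7.** C5–O is broken and re-formed (epimer at C5). The reduction is expected to deliver the cis lactone, the target needs trans, and C5–O is the one bond of the lactone that ionises. The demand is that C4 stays untouched. 7 must also be diastereomerically pure, because any trans-lactone from the minor reduction product has the opposite configuration at C4 and would count as the enantiomer of 8.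

**7 to 5.** The C–H bond at the carbinol carbon and the lactone acyl C–O bond are cut. Two stereocentres become one labile centre α to an aryl ketone, which suits dynamic kinetic resolution, and the precursor is racemic. The demands are fast epimerisation of 5, ligand control of the carbinol, and substrate selection of the α-centre.

**5 to 3 + 4.** The bond between the ketone α-carbon and the CH2 of the ester arm is cut (enolate alkylation). The demand is mono C-alkylation.

**3 to 1 + 2.** The bond between the α-carbon and the 3,5-dimethoxyphenyl ring is cut. Palladium-catalysed α-arylation joins two commercial aromatics with no regiochemical choice. A Friedel–Crafts acylation with the arylacetic acid would set the very nucleophilic 3,5-dimethoxyphenyl ring against the intended arene. The demand is monoarylation.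

## Other disconnections considered

**Alternative 1:** The cut is at C3a–C7a, C4–C5 and C6–C7, leading to the ynol-ether diyne A2 and the enyne A3.
- Forward step: [Rh(cod)2]BF4 with BINAP (a cationic monovalent rhodium catalyst) couples A2 and A3 through a rhodacyclopentadiene, alkyne insertion and reductive elimination to the 7-silyl dihydrobenzofuran A1. Protodesilylation of A1 gives 17.
- In favour: three C–C bonds and both rings form in one step with the styryl arm already in place, and only desilylation and demethylation remain. On bonds formed per step and on steps after the key step this is better than the chosen plan. The silyl group steers the styryl unit to C5, so regiochemistry is addressed as well as in the coumalate route.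
- Against: A2 must already carry both stereocentres, so it needs its own asymmetric sequence, probably no shorter than the lactone route. A2 is an alkynyl ether of an electron-rich secondary benzylic alcohol, a class prone to sigmatropic and retro-ene loss of the ether on warming. A3 can self-trimerise. The chiral ligand has no stereocentre to control.
- Comparison: both plans keep the stereocentres outside the reacting π-system (equal). The metallacycle route is more convergent, but the chosen pericyclic route starts from a far more stable and accessible precursor.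

**Alternative 2:** The cut is at C3–C3a, leading back to the enantioenriched flavanone A5.
- Forward step: PhI(OAc)2 with H2SO4 in trimethyl orthoformate would iodinate the enol ether at C3, and the benzo-ring carbon would shift from the carbonyl carbon to C3. This contracts the ring to the trans ester A4, with bromine at C5 for a later Heck reaction with A9.
- In favour: A5 is a few steps from commercial materials by catalytic asymmetric conjugate arylation, the rearrangement is an established reaction type, and trans geometry is the expected outcome. Up to the dihydrobenzofuran core this route is shorter than the chosen plan.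
- Against: C3 carries an ester where the target has the 3,5-dihydroxyphenyl group. The exchange (for instance decarboxylative radical arylation) adds steps, passes through a C3 radical that can fragment by opening the ring, and must tolerate the aryl bromide. The electron-rich 2-aryl group favours the competing aryl shift to an isoflavone and dehydrogenation to a flavone. The strongly acidic medium can racemise C2 through reversible ring opening.
- Comparison: in both plans the trans relation rests on thermodynamic or substrate control (equal). Overall step count would be equal at best, and the chosen plan carries both aryl groups from the start.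

**Alternative 3:** The cut is at O1–C2 and C2–C3, leading to the sulfone A7 and a chiral benzylic sulfonium salt such as A8 (used as whichever enantiomer the sense of induction requires for the 2S,3S product).
- Forward step: base releases the ortho-quinone methide from A7, the ylide from A8 adds to the methide carbon, and the phenoxide displaces the sulfide to give the bromide A6. A Heck reaction of A6 with A9 gives 17.
- In favour: the dihydrofuran ring and both stereocentres form in one step, trans geometry follows from anti addition and SN2 closure, and only two steps remain. This is clearly shorter than the chosen plan.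
- Against: enantiocontrol depends on a stoichiometric chiral sulfide and on a semi-stabilised, electron-rich benzylic ylide. Its addition may be reversible, and its facial selectivity towards a hindered aryl-substituted quinone methide is less predictable than for ester-stabilised ylides. Both centres are created at once, so both faces must be controlled. 3,4-Dimethoxybenzyl sulfonium salts ionise easily.
- Comparison: the chosen plan fixes configuration by catalytic transfer hydrogenation and a thermodynamic relay, and its key step cannot erode it. Alternative 3 is riskier in enantiopurity but roughly half as long.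

Key step: step 6

Remark: hydride delivery in step 3 is assumed to follow the Felkin–Anh sense (hydride anti to the 3,5-dimethoxyphenyl group), so the (R,R)-ligand fixes the 3R centre. With the opposite sense, the (S,S)-ligand would lead to 8 directly and step 4 would be dropped.

## Route

Step 1
Reactants: 1 1-(3,4-dimethoxyphenyl)ethan-1-one; 2 1-bromo-3,5-dimethoxybenzene
Product: 3 1-(3,4-dimethoxyphenyl)-2-(3,5-dimethoxyphenyl)ethan-1-one
Conditions: Pd2(dba)3 (1.5 mol%), Xantphos (3.6 mol%), NaOtBu (2.2 equiv), THF, 70 °C
Reagents that add atoms: none
Why: Palladium-catalysed α-arylation of a methyl ketone enolate; the wide-bite-angle bisphosphine favours monoarylation and the more acidic product rests as its enolate. The new bond can form at only one position on each partner, so no regiochemical question arises.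

Step 2
Reactants: 3 1-(3,4-dimethoxyphenyl)-2-(3,5-dimethoxyphenyl)ethan-1-one; 4 methyl bromoacetate
Product: 5 methyl 4-(3,4-dimethoxyphenyl)-3-(3,5-dimethoxyphenyl)-4-oxobutanoate (racemic)
Conditions: LiHMDS (1.05 equiv), THF, −78 °C; then 4, −78 → 0 °C
Reagents that add atoms: none
Why: Enolate alkylation; the stabilised deoxybenzoin enolate C-alkylates the α-halo ester by SN2. The new centre is deliberately racemic because it is configurationally labile and is resolved dynamically in step 3.

Step 3
Reactants: 5 methyl 4-(3,4-dimethoxyphenyl)-3-(3,5-dimethoxyphenyl)-4-oxobutanoate (racemic)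
Product: 7 (4R,5R)-5-(3,4-dimethoxyphenyl)-4-(3,5-dimethoxyphenyl)oxolan-2-one (cis-lactone), via syn-hydroxy ester 6 (not isolated)
Conditions: RuCl(p-cymene)[(R,R)-TsDPEN] (2 mol%), HCO2H/Et3N (1:1), DMF, 40 °C; then PPTS (cat.), PhMe, 60 °C
Reagents that add atoms: none
Why: Noyori-type asymmetric transfer hydrogenation with dynamic kinetic resolution; the benzylic hydrogen α to the aryl ketone exchanges in the amine/formate medium while the ketone is reduced. The (R,R)-ligand should give the R carbinol as for simple aryl ketones, and the Felkin–Anh preference should select the 3R ketone enantiomer, giving syn ester 6. Ester 6 lactonises with retention to 7, which is freed here from any trans-lactone arising from the minor diastereomer.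

Step 4
Reactants: 7 (4R,5R)-5-(3,4-dimethoxyphenyl)-4-(3,5-dimethoxyphenyl)oxolan-2-one
Product: 8 (4R,5S)-5-(3,4-dimethoxyphenyl)-4-(3,5-dimethoxyphenyl)oxolan-2-one (trans-lactone)
Conditions: TFA (5 equiv), CH2Cl2 (0.02 M), 0 → 23 °C
Reagents that add atoms: none
Why: Acid-catalysed epimerisation of a γ-aryl lactone by reversible ionisation of C5–O to a para-methoxy-stabilised benzylic cation and 5-exo return of the carboxyl group, the reaction type known for 2-aryl tetrahydrofuran lignans. C4 is untouched and directs C5 to the more stable trans arrangement (5S).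

Step 5
Reactants: 8 (4R,5S)-5-(3,4-dimethoxyphenyl)-4-(3,5-dimethoxyphenyl)oxolan-2-one
Product: 9 tert-butyl{[(4R,5S)-5-(3,4-dimethoxyphenyl)-4-(3,5-dimethoxyphenyl)-4,5-dihydrofuran-2-yl]oxy}dimethylsilane
Conditions: LDA (1.1 equiv), TBSCl (1.2 equiv), DMPU, THF, −78 → 0 °C; pentane, filtration, no aqueous work-up
Reagents that add atoms: tert-butyldimethylsilyl chloride, CC(C)(C)[Si](C)(C)Cl
Why: Kinetic lactone enolate formation and O-silylation in a dipolar medium give the cyclic silyl ketene acetal. Only the C3 hydrogen is removed, so neither stereocentre takes part; tert-butyldimethylsilyl is chosen so that the acetal can be handled.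

Step 6
Reactants: 9 tert-butyl{[(4R,5S)-5-(3,4-dimethoxyphenyl)-4-(3,5-dimethoxyphenyl)-4,5-dihydrofuran-2-yl]oxy}dimethylsilane; 10 methyl 2-oxo-2H-pyran-5-carboxylate (methyl coumalate)
Product: 13 methyl (2S,3S)-2-(3,4-dimethoxyphenyl)-3-(3,5-dimethoxyphenyl)-2,3-dihydro-1-benzofuran-5-carboxylate, via bridged lactone cycloadduct 11 (not isolated), via silyloxy dihydroarene 12 (not isolated)
Conditions: 10 (1.3 equiv), PhMe, 100 °C, sealed tube; then DBU (1.2 equiv), 23 °C
Reagents that add atoms: none
Why: The closest known reaction type is the inverse-electron-demand Diels–Alder reaction of methyl coumalate with ketene acetals, which gives para-substituted benzoates after loss of CO2 and an alcohol. The nucleophilic C3 of 9 bonds to C6 of 10 (the vinylogous acceptor terminus) and the acetal carbon to C3 of 10; this asynchronous [4+2] closes the new six-membered carbocycle as a two-bond annulation onto the existing five-membered ring and gives 11. Retro-[4+2] loss of CO2 from 11 gives the cis-fused diene 12; DBU then removes the C3a hydrogen, which is vinylogous to the ester, and the dienolate expels silanolate from C7a to aromatise. Regiochemistry follows from the polarity of both partners and places the ester para to the acetal oxygen, at C5. Retention of O1 is secured in two ways: silanolate is the better nucleofuge, and in the planar dienolate the exocyclic C7a–OSi bond can stand parallel to the C3a π-orbital while the ring fusion holds C7a–O1 far from parallel; this is why aromatisation is run with base and not with acid. The sp3 centres created in 11 and 12 are all destroyed on aromatisation, so facial and endo/exo selectivity are irrelevant. C2 and C3 of the product lie outside the reacting π-system and keep their trans arrangement; (4R,5S) in 9 becomes (2S,3S) in 13 by a change of CIP rank only.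

Step 7
Reactants: 13 methyl (2S,3S)-2-(3,4-dimethoxyphenyl)-3-(3,5-dimethoxyphenyl)-2,3-dihydro-1-benzofuran-5-carboxylate
Product: 14 [(2S,3S)-2-(3,4-dimethoxyphenyl)-3-(3,5-dimethoxyphenyl)-2,3-dihydro-1-benzofuran-5-yl]methanol
Conditions: LiAlH4, THF, 0 °C
Reagents that add atoms: none
Why: Hydride reduction of an aryl ester to the benzylic alcohol; the methyl ethers and the cyclic benzylic ether are inert to hydride.

Step 8
Reactants: 14 [(2S,3S)-2-(3,4-dimethoxyphenyl)-3-(3,5-dimethoxyphenyl)-2,3-dihydro-1-benzofuran-5-yl]methanol
Product: 15 (2S,3S)-2-(3,4-dimethoxyphenyl)-3-(3,5-dimethoxyphenyl)-2,3-dihydro-1-benzofuran-5-carbaldehyde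
Conditions: MnO2 (activated, excess), CH2Cl2, 23 °C
Reagents that add atoms: none
Why: Selective oxidation of a benzylic alcohol with activated MnO2 stops at the aldehyde. The neutral, heterogeneous conditions leave the C3 hydrogen and the C2–O1 bond alone.

Step 9
Reactants: 15 (2S,3S)-2-(3,4-dimethoxyphenyl)-3-(3,5-dimethoxyphenyl)-2,3-dihydro-1-benzofuran-5-carbaldehyde; 16 diethyl [(3,5-dimethoxyphenyl)methyl]phosphonate
Product: 17 (2S,3S)-2-(3,4-dimethoxyphenyl)-3-(3,5-dimethoxyphenyl)-5-[(E)-2-(3,5-dimethoxyphenyl)ethenyl]-2,3-dihydro-1-benzofuran
Conditions: KOtBu (1.3 equiv), THF, 0 → 23 °C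
Reagents that add atoms: none
Why: Horner–Wadsworth–Emmons olefination with a benzylic phosphonate anion; reversible addition and elimination through the anti oxaphosphetane should give the E-stilbene. The aldehyde is non-enolisable and the C3 hydrogen is far too weakly acidic for the alkoxide at this temperature.

Step 10
Reactants: 17 (2S,3S)-2-(3,4-dimethoxyphenyl)-3-(3,5-dimethoxyphenyl)-5-[(E)-2-(3,5-dimethoxyphenyl)ethenyl]-2,3-dihydro-1-benzofuran
Product: 18 4-[(2S,3S)-3-(3,5-dihydroxyphenyl)-5-[(E)-2-(3,5-dihydroxyphenyl)ethenyl]-2,3-dihydro-1-benzofuran-2-yl]benzene-1,2-diol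
Conditions: BBr3 (12 equiv), CH2Cl2, −78 → 0 °C, dark; then H2O, 0 °C
Reagents that add atoms: none
Why: Lewis-acid cleavage of aryl methyl ethers, in which bromide attacks the methyl group of each O–boron adduct. The stereocentres are not involved provided C2–O1 holds, and a transient ionisation at C2 would be expected to re-close trans under control of C3.

## Compound list

1 | 1-(3,4-dimethoxyphenyl)ethan-1-one | CC(=O)c1ccc(OC)c(OC)c1 | starting material
2 | 1-bromo-3,5-dimethoxybenzene | COc1cc(Br)cc(OC)c1 | starting material
3 | 1-(3,4-dimethoxyphenyl)-2-(3,5-dimethoxyphenyl)ethan-1-one | COc1cc(CC(=O)c2ccc(OC)c(OC)c2)cc(OC)c1 | intermediate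
4 | methyl bromoacetate | COC(=O)CBr | starting material
5 | methyl 4-(3,4-dimethoxyphenyl)-3-(3,5-dimethoxyphenyl)-4-oxobutanoate (racemic) | COC(=O)CC(c1cc(OC)cc(OC)c1)C(=O)c1ccc(OC)c(OC)c1 | intermediate
6 | methyl (3R,4R)-4-(3,4-dimethoxyphenyl)-3-(3,5-dimethoxyphenyl)-4-hydroxybutanoate (syn-hydroxy ester, not isolated) | COC(=O)C[C@H](c1cc(OC)cc(OC)c1)[C@@H](O)c1ccc(OC)c(OC)c1 | intermediate
7 | (4R,5R)-5-(3,4-dimethoxyphenyl)-4-(3,5-dimethoxyphenyl)oxolan-2-one (cis) | O=C1C[C@H](c2cc(OC)cc(OC)c2)[C@H](c2ccc(OC)c(OC)c2)O1 | intermediate
8 | (4R,5S)-5-(3,4-dimethoxyphenyl)-4-(3,5-dimethoxyphenyl)oxolan-2-one (trans) | O=C1C[C@H](c2cc(OC)cc(OC)c2)[C@@H](c2ccc(OC)c(OC)c2)O1 | intermediate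
9 | tert-butyl{[(4R,5S)-5-(3,4-dimethoxyphenyl)-4-(3,5-dimethoxyphenyl)-4,5-dihydrofuran-2-yl]oxy}dimethylsilane | CC(C)(C)[Si](C)(C)OC1=C[C@H](c2cc(OC)cc(OC)c2)[C@@H](c2ccc(OC)c(OC)c2)O1 | intermediate
10 | methyl 2-oxo-2H-pyran-5-carboxylate (methyl coumalate) | COC(=O)C1=COC(=O)C=C1 | starting material
11 | bridged lactone cycloadduct (2-oxabicyclo[2.2.2]octenone: acetal carbon of 9 bonded to C3 and C3 of 9 bonded to C6 of the former pyrone; ester on the ring alkene; aryl-bearing centres as in 9, new centres undefined; not isolated) | COC(=O)C1=CC2C(=O)OC1C3C2(O[Si](C)(C)C(C)(C)C)O[C@H](c1ccc(OC)c(OC)c1)[C@H]3c1cc(OC)cc(OC)c1 | intermediate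
12 | methyl (2S,3R)-7a-[(tert-butyldimethylsilyl)oxy]-2-(3,4-dimethoxyphenyl)-3-(3,5-dimethoxyphenyl)-2,3,3a,7a-tetrahydro-1-benzofuran-5-carboxylate (cis-fused, C3a and C7a undefined; aryl groups trans; not isolated) | COC(=O)C1=CC2[C@H](c3cc(OC)cc(OC)c3)[C@@H](c3ccc(OC)c(OC)c3)OC2(O[Si](C)(C)C(C)(C)C)C=C1 | intermediate
13 | methyl (2S,3S)-2-(3,4-dimethoxyphenyl)-3-(3,5-dimethoxyphenyl)-2,3-dihydro-1-benzofuran-5-carboxylate | COC(=O)c1ccc2c(c1)[C@H](c1cc(OC)cc(OC)c1)[C@@H](c1ccc(OC)c(OC)c1)O2 | intermediate
14 | [(2S,3S)-2-(3,4-dimethoxyphenyl)-3-(3,5-dimethoxyphenyl)-2,3-dihydro-1-benzofuran-5-yl]methanol | OCc1ccc2c(c1)[C@H](c1cc(OC)cc(OC)c1)[C@@H](c1ccc(OC)c(OC)c1)O2 | intermediate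
15 | (2S,3S)-2-(3,4-dimethoxyphenyl)-3-(3,5-dimethoxyphenyl)-2,3-dihydro-1-benzofuran-5-carbaldehyde | O=Cc1ccc2c(c1)[C@H](c1cc(OC)cc(OC)c1)[C@@H](c1ccc(OC)c(OC)c1)O2 | intermediate
16 | diethyl [(3,5-dimethoxyphenyl)methyl]phosphonate | CCOP(=O)(Cc1cc(OC)cc(OC)c1)OCC | starting material
17 | (2S,3S)-2-(3,4-dimethoxyphenyl)-3-(3,5-dimethoxyphenyl)-5-[(E)-2-(3,5-dimethoxyphenyl)ethenyl]-2,3-dihydro-1-benzofuran | COc1cc(OC)cc(/C=C/c2ccc3c(c2)[C@H](c2cc(OC)cc(OC)c2)[C@@H](c2ccc(OC)c(OC)c2)O3)c1 | intermediate
18 | 4-[(2S,3S)-3-(3,5-dihydroxyphenyl)-5-[(E)-2-(3,5-dihydroxyphenyl)ethenyl]-2,3-dihydro-1-benzofuran-2-yl]benzene-1,2-diol | Oc1cc(O)cc(/C=C/c2ccc3c(c2)[C@H](c2cc(O)cc(O)c2)[C@@H](c2ccc(O)c(O)c2)O3)c1 | target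

## Step count and least certain steps

Total step count: 10. Longest linear sequence: 10 steps (1 and 2 to 18); 4, 10 and 16 are bought.

**Step 6 (key step).** The most likely failure is aromatisation of 12 by expulsion of the ring oxygen (cleavage of C7a–O1) in competition with loss of silanolate. A slow cycloaddition at the hindered acetal carbon would also give the ketene acetal time to hydrolyse or rearrange. The fallback accepts the ring opening and re-forms the ring. Starting from 12 (made from 9 and 10 as before), the ring-opened product is the aryl silyl ether methyl 4-[(tert-butyldimethylsilyl)oxy]-3-[(1S,2S)-2-(3,4-dimethoxyphenyl)-1-(3,5-dimethoxyphenyl)-2-hydroxyethyl]benzoate F1. TBAF buffered with AcOH frees the phenol, methyl 3-[(1S,2S)-2-(3,4-dimethoxyphenyl)-1-(3,5-dimethoxyphenyl)-2-hydroxyethyl]-4-hydroxybenzoate F2. Catalytic TsOH in toluene then ionises the 3,4-dimethoxybenzylic alcohol and the phenol closes the five-membered ring anti to the neighbouring aryl group, returning to 13. Here O1–C2 is made by SN1 cyclodehydration under control of C3 rather than carried through from the lactone.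

**Step 3.** The most likely failure is α-epimerisation of 5 that is slow relative to hydride transfer, or weak syn/anti discrimination. The reduction would then behave as a plain kinetic resolution, and the diastereomer ratio becomes the enantiomer ratio once step 4 has reset C5. The fallback replaces asymmetric catalysis by classical resolution. Starting from 5, NaBH4 in MeOH gives the racemic hydroxy ester mixture methyl 4-(3,4-dimethoxyphenyl)-3-(3,5-dimethoxyphenyl)-4-hydroxybutanoate F3. TFA in CH2Cl2 lactonises and equilibrates it to the racemic trans-lactone (4RS,5SR)-5-(3,4-dimethoxyphenyl)-4-(3,5-dimethoxyphenyl)oxolan-2-one F4. Aminolysis with (S)-1-phenylethanamine and AlMe3 gives two diastereomeric hydroxy amides, from which (3R,4S)-4-(3,4-dimethoxyphenyl)-3-(3,5-dimethoxyphenyl)-4-hydroxy-N-[(1S)-1-phenylethyl]butanamide F5 is separated by crystallisation or chromatography. TsOH in hot toluene relactonises F5 with loss of the amine and returns to 8.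

**Step 4.** The most likely failure is loss of the C4 proton from the benzylic cation (E1) followed by reprotonation of the resulting stilbene-type acid, which would erode the configuration at C4. Friedel–Crafts alkylation of a dimethoxyaryl ring by the cation is a second risk if the solution is not dilute. The fallback inverts C5 stereospecifically instead of equilibrating. Starting from 7, LiOH in THF/H2O opens the lactone; cold acidification just before use gives (3R,4R)-4-(3,4-dimethoxyphenyl)-3-(3,5-dimethoxyphenyl)-4-hydroxybutanoic acid F6. Mitsunobu lactonisation (PPh3, DIAD, THF, 0 °C) closes the ring with inversion at the carbinol carbon and returns to 8.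

**Step 10.** The most likely failure is Lewis-acid ionisation of C2–O1 in competition with demethylation. This opens the ring and allows epimerisation or oligomerisation through the quinone-methide-type cation; HBr addition to the stilbene is a lesser risk. The fallback separates unmasking from ring closure. Starting from 17, demethylation is taken to completion with the ring allowed to open, and aqueous work-up gives the seco octol 4-[(2S)-2-(3,5-dihydroxyphenyl)-2-{5-[(E)-2-(3,5-dihydroxyphenyl)ethenyl]-2-hydroxyphenyl}-1-hydroxyethyl]benzene-1,2-diol F7 as a mixture of carbinol epimers. Catalytic TsOH in MeCN at 23 °C under argon then regenerates the para-quinone methide, and the neighbouring phenol adds anti to the C3 aryl group, returning to 18.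

## Further compounds

F1 | step 6 | methyl 4-[(tert-butyldimethylsilyl)oxy]-3-[(1S,2S)-2-(3,4-dimethoxyphenyl)-1-(3,5-dimethoxyphenyl)-2-hydroxyethyl]benzoate | COC(=O)c1ccc(O[Si](C)(C)C(C)(C)C)c(c1)[C@H](c1cc(OC)cc(OC)c1)[C@@H](c1ccc(OC)c(OC)c1)O
F2 | step 6 | methyl 3-[(1S,2S)-2-(3,4-dimethoxyphenyl)-1-(3,5-dimethoxyphenyl)-2-hydroxyethyl]-4-hydroxybenzoate | COC(=O)c1ccc(O)c(c1)[C@H](c1cc(OC)cc(OC)c1)[C@@H](c1ccc(OC)c(OC)c1)O
F3 | step 3 | methyl 4-(3,4-dimethoxyphenyl)-3-(3,5-dimethoxyphenyl)-4-hydroxybutanoate (racemic, both diastereomers) | COC(=O)CC(c1cc(OC)cc(OC)c1)C(O)c1ccc(OC)c(OC)c1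
F4 | step 3 | (4RS,5SR)-5-(3,4-dimethoxyphenyl)-4-(3,5-dimethoxyphenyl)oxolan-2-one (racemic trans-lactone, both enantiomers shown) | O=C1C[C@H](c2cc(OC)cc(OC)c2)[C@@H](c2ccc(OC)c(OC)c2)O1.O=C1C[C@@H](c2cc(OC)cc(OC)c2)[C@H](c2ccc(OC)c(OC)c2)O1
F5 | step 3 | (3R,4S)-4-(3,4-dimethoxyphenyl)-3-(3,5-dimethoxyphenyl)-4-hydroxy-N-[(1S)-1-phenylethyl]butanamide | O=C(N[C@@H](C)c1ccccc1)C[C@H](c1cc(OC)cc(OC)c1)[C@@H](c1ccc(OC)c(OC)c1)O
F6 | step 4 | (3R,4R)-4-(3,4-dimethoxyphenyl)-3-(3,5-dimethoxyphenyl)-4-hydroxybutanoic acid | OC(=O)C[C@H](c1cc(OC)cc(OC)c1)[C@H](c1ccc(OC)c(OC)c1)O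
F7 | step 10 | 4-[(2S)-2-(3,5-dihydroxyphenyl)-2-{5-[(E)-2-(3,5-dihydroxyphenyl)ethenyl]-2-hydroxyphenyl}-1-hydroxyethyl]benzene-1,2-diol (carbinol epimers) | Oc1cc(O)cc(/C=C/c2ccc(O)c(c2)[C@H](c2cc(O)cc(O)c2)C(O)c2ccc(O)c(O)c2)c1
A1 | alternative 1 | triethyl{(2S,3S)-2-(3,4-dimethoxyphenyl)-3-(3,5-dimethoxyphenyl)-5-[(E)-2-(3,5-dimethoxyphenyl)ethenyl]-2,3-dihydro-1-benzofuran-7-yl}silane | COc1cc(OC)cc(/C=C/c2cc([Si](CC)(CC)CC)c3c(c2)[C@H](c2cc(OC)cc(OC)c2)[C@@H](c2ccc(OC)c(OC)c2)O3)c1
A2 | alternative 1 | triethyl({[(1S,2R)-1-(3,4-dimethoxyphenyl)-2-(3,5-dimethoxyphenyl)but-3-yn-1-yl]oxy}ethynyl)silane | CC[Si](CC)(CC)C#CO[C@H](c1ccc(OC)c(OC)c1)[C@H](C#C)c1cc(OC)cc(OC)c1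
A3 | alternative 1 | 1-[(1E)-but-1-en-3-yn-1-yl]-3,5-dimethoxybenzene | C#C/C=C/c1cc(OC)cc(OC)c1
A4 | alternative 2 | methyl (2S,3S)-5-bromo-2-(3,4-dimethoxyphenyl)-2,3-dihydro-1-benzofuran-3-carboxylate (2,3-trans) | Brc1ccc2c(c1)[C@H](C(=O)OC)[C@@H](c1ccc(OC)c(OC)c1)O2
A5 | alternative 2 | (2S)-6-bromo-2-(3,4-dimethoxyphenyl)-2,3-dihydro-4H-chromen-4-one | O=C1C[C@@H](c2ccc(OC)c(OC)c2)Oc2ccc(Br)cc21
A6 | alternative 3 | (2S,3S)-5-bromo-2-(3,4-dimethoxyphenyl)-3-(3,5-dimethoxyphenyl)-2,3-dihydro-1-benzofuran | Brc1ccc2c(c1)[C@H](c1cc(OC)cc(OC)c1)[C@@H](c1ccc(OC)c(OC)c1)O2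
A7 | alternative 3 | 4-bromo-2-[(3,5-dimethoxyphenyl)(4-methylbenzenesulfonyl)methyl]phenol (racemic) | Cc1ccc(cc1)S(=O)(=O)C(c1cc(OC)cc(OC)c1)c1cc(Br)ccc1O
A8 | alternative 3 | trans-1-[(3,4-dimethoxyphenyl)methyl]-2,5-dimethylthiolan-1-ium tetrafluoroborate (one enantiomer; stereocentres left unspecified in the SMILES) | CC1CCC(C)[S+]1Cc1ccc(OC)c(OC)c1.F[B-](F)(F)F
A9 | alternative 2 | 1-ethenyl-3,5-dimethoxybenzene | C=Cc1cc(OC)cc(OC)c1
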